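The cyclohexene ring is cut at C1–C6 and C2–C3 (C1 = quaternary carbinol, C2 = CH–OAc, C3/C6 = CH–OBz, C4=C5 alkene, C7 = CH2OBz). The feature exploited is the pairing of cis allylic benzoates at C3/C6 with a cis C1/C2 diol on the opposite ring face. One enantioselective, formyl-endo Diels–Alder reaction builds the carbocycle and all four stereocentres. Its partners are (1E,3E)-1,4-dibenzoyloxybutadiene, which already carries two of the target's esters, and 2,2-dimethyl-1,3-dioxole-4-carbaldehyde, a ring-locked cis-enediol whose formyl carbon becomes C7. Four routine steps (reduction, benzoylation, ketal hydrolysis, selective acetylation) finish the synthesis.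

Key step: step 5

Remarks on the chemistry (the locants above are kept for all intermediates):
- Stereochemical check: in the target, O1 and O2 lie on one ring face and O3, O6 and C7 on the other, which is (1R,2S,3R,6S). Cycloadduct 10 as drawn below has the same arrangement at all four centres, so its structure needs no correction.
- Assumption: the sense of induction is taken from the accepted binding model for 2-substituted enals on proline-derived oxazaborolidinium ions. Both catalyst antipodes are commercial.
- Precursor design: the isopropylidene ketal is kept. Its methyl groups disfavour the dioxole-endo topology, and it is removed by acid, which leaves the esters intact. A carbonate would be more reactive, but it favours the all-cis topology and cannot be cleaved safely beside benzoates.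
- Dienophile source: it is made by dehydrogenating commercial glyceraldehyde acetonide, not by formylating the volatile, acid-labile parent dioxole.

Step 1
Reactants: 1 2,5-dimethoxytetrahydrofuran (cis/trans mixture)
Product: 2 succinaldehyde (butanedial)
Conditions: H2O, 90 °C; distil off MeOH/H2O; extract into CH2Cl2, dry, use at once
Reagents that add atoms: water, O
Why: Neutral aqueous acetal hydrolysis, driven by distilling out methanol, frees the dialdehyde without the acid or base that would start its aldol self-condensation.

Step 2
Reactants: 2 succinaldehyde; 3 benzoyl chloride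
Product: 6 (1E,3E)-buta-1,3-diene-1,4-diyl dibenzoate, via 4-oxobut-1-enyl benzoate 4 (not isolated), via E/Z-mixed dienyl dibenzoate 5 (not isolated)
Conditions: BzCl (2.5 equiv), Et3N, DMAP (cat.), CH2Cl2, 0 °C → reflux; aqueous wash, swap to PhMe, I2 (cat.), 80 °C; crystallise
Reagents that add atoms: benzoyl chloride, O=C(Cl)c1ccccc1
Why: Double enol O-acylation of a 1,4-dialdehyde: amine/DMAP-mediated benzoylation traps the first enol as 4, whose CH2 is then flanked by formyl and vinyl groups and enolises readily to give 5, and iodine-catalysed E/Z equilibration followed by crystallisation funnels the isomers into the least hindered E,E diene.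

Step 3
Reactants: 7 (R)-2,2-dimethyl-1,3-dioxolane-4-carbaldehyde (glyceraldehyde acetonide; any enantiomeric composition serves)
Product: 8 4-{[(tert-butyldimethylsilyl)oxy]methylidene}-2,2-dimethyl-1,3-dioxolane (E/Z mixture)
Conditions: TBSOTf, Et3N, CH2Cl2, 0 °C
Reagents that add atoms: tert-butyldimethylsilyl trifluoromethanesulfonate, CC(C)(C)[Si](C)(C)OS(=O)(=O)C(F)(F)F
Why: Soft enolisation and O-silylation (silyl triflate/amine) of an α-branched aldehyde gives the exocyclic enol silane under conditions too mild for β-alkoxide loss or ketal cleavage, the stereocentre of 7 being erased on purpose and both alkene isomers converging in step 4.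

Step 4
Reactants: 8 silyl enol ether
Product: 9 2,2-dimethyl-1,3-dioxole-4-carbaldehyde
Conditions: Pd(OAc)2 (10 mol %), O2 (1 atm), DMSO, 25–40 °C
Reagents that add atoms: none
Why: Saegusa–Ito oxidation in its aerobic catalytic form: the enol silane hands its enolate to divalent palladium, the only β-hydrogens sit on the ring CH2 so syn β-hydride elimination can only create the endocyclic C=C of the push–pull enal, and O2 returns zerovalent palladium to Pd(OAc)2.

Step 5
Reactants: 6 (1E,3E)-buta-1,3-diene-1,4-diyl dibenzoate (1.5 equiv); 9 2,2-dimethyl-1,3-dioxole-4-carbaldehyde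
Product: 10 (3aR,4S,7R,7aS)-3a-formyl-2,2-dimethyl-3a,4,7,7a-tetrahydro-1,3-benzodioxole-4,7-diyl dibenzoate. This is the cis-fused C1,C2-acetonide with both ketal oxygens on one face and the C3-OBz, C6-OBz and C1-CHO groups on the other, (1R,2S,3R,6S) in target locants.
Conditions: (R)-3,3-diphenyl-1-(o-tolyl)tetrahydro-1H,3H-pyrrolo[1,2-c][1,3,2]oxazaborole (20 mol %), HN(SO2CF3)2 (18 mol %, kept below the boron component so that no free acid remains), CH2Cl2, −40 °C → rt
Reagents that add atoms: none
Why: Proposed new method: the cationic boron binds the formyl oxygen of 9 (the most Lewis-basic site present, a vinylogous carbonate carbonyl), which lowers the LUMO of the donor-substituted C1=C2 bond enough for a normal-demand, concerted but asynchronous [4π+2π] cycloaddition with 6 in which C2–C3, at the enal β-carbon, forms ahead of C1–C6. The closest known reaction types are thermal Diels–Alder additions of E,E-1,4-diacyloxybutadienes to vinylene carbonate and oxazaborolidinium-catalysed additions of dienes to 2-substituted acroleins; what is new is the pairing of a doubly oxygenated enal with a diacyloxydiene. The single new ring, the six-membered carbocycle, closes intermolecularly by suprafacial bonding at both diene termini and both dienophile carbons. C1 and C2 receive cis oxygens because the enediol geometry is locked in the dioxole ring, and C3 and C6 receive cis benzoates because both diene double bonds are E. The relation between these two pairs requires the formyl-endo, dioxole-exo topology, which the substrate secures through secondary overlap of the activated formyl group and through the ketal methyl groups, which would press on C4 and C5 of the diene in the opposite topology; the symmetric diene removes any regiochemical issue. The absolute configuration requires bonding to the Si face of the formyl-bearing carbon, the face that the (R)-catalyst should leave open when the s-trans enal, held by a formyl C–H···O contact, stacks on a catalyst phenyl group.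

Step 6
Reactants: 10 cycloadduct aldehyde
Product: 11 C7 primary alcohol (3a-hydroxymethyl analogue of 10, all four centres unchanged)
Conditions: NaBH4, THF/MeOH, −20 → 0 °C; aq NH4Cl
Reagents that add atoms: none
Why: Chemoselective borohydride reduction of a non-enolisable aldehyde is far faster than attack on benzoates and touches no stereocentre, and a possible C6→C7 benzoyl shift is harmless because step 7 benzoylates whichever hydroxyl is free and gives the same 12.

Step 7
Reactants: 11 alcohol; 3 benzoyl chloride
Product: 12 C3,C6,C7-tribenzoate C1,C2-acetonide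
Conditions: BzCl, pyridine, DMAP (cat.), CH2Cl2, 0 °C → rt
Reagents that add atoms: benzoyl chloride, O=C(Cl)c1ccccc1
Why: Nucleophile-catalysed esterification (acyl chloride, pyridine/DMAP) of the only free hydroxyl, with no stereocentre involved.

Step 8
Reactants: 12 tribenzoate acetonide
Product: 13 C1,C2-diol tribenzoate (spatial arrangement as in the target; C1 reads S here only because the ligand ranking changes)
Conditions: CF3CO2H/H2O (9:1), CH2Cl2, 0 °C → rt
Reagents that add atoms: none
Why: Acid-catalysed ketal hydrolysis breaks only the bonds to the ketal carbon, so C1 and C2 keep their configuration, while benzoates are inert to aqueous trifluoroacetic acid at this temperature and acyl migration is slow under acid.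

Step 9
Reactants: 13 diol
Product: 14 target, (1R,2S,3R,6S)-2-acetoxy-1-[(benzoyloxy)methyl]-1-hydroxycyclohex-4-ene-3,6-diyl dibenzoate
Conditions: Ac2O (1.5 equiv), pyridine, 0 °C → rt
Reagents that add atoms: acetic anhydride, CC(=O)OC(C)=O
Why: Site-selective acylation: the secondary C2 hydroxyl is acetylated by Ac2O/pyridine, whereas the tertiary C1 hydroxyl, crowded by C2, C6 and C7, stays free without forcing catalysis.

Compound list
1 | 2,5-dimethoxytetrahydrofuran | COC1CCC(OC)O1 | starting material
2 | succinaldehyde | O=CCCC=O | intermediate
3 | benzoyl chloride | O=C(Cl)c1ccccc1 | starting material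
4 | 4-oxobut-1-en-1-yl benzoate (not isolated, geometry mixed) | O=CCC=COC(=O)c1ccccc1 | intermediate
5 | buta-1,3-diene-1,4-diyl dibenzoate, E/Z mixture (not isolated) | O=C(OC=CC=COC(=O)c1ccccc1)c1ccccc1 | intermediate
6 | (1E,3E)-buta-1,3-diene-1,4-diyl dibenzoate | O=C(O/C=C/C=C/OC(=O)c1ccccc1)c1ccccc1 | intermediate
7 | (R)-2,2-dimethyl-1,3-dioxolane-4-carbaldehyde | CC1(C)OC[C@@H](O1)C=O | starting material
8 | 4-{[(tert-butyldimethylsilyl)oxy]methylidene}-2,2-dimethyl-1,3-dioxolane (E/Z) | CC1(C)OCC(=CO[Si](C)(C)C(C)(C)C)O1 | intermediate
9 | 2,2-dimethyl-1,3-dioxole-4-carbaldehyde | CC1(C)OC=C(C=O)O1 | intermediate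
10 | cycloadduct aldehyde (C1,C2-acetonide, C3/C6 dibenzoate) | CC1(C)O[C@H]2[C@H](OC(=O)c3ccccc3)C=C[C@H](OC(=O)c3ccccc3)[C@@]2(C=O)O1 | intermediate
11 | C7 alcohol | CC1(C)O[C@H]2[C@H](OC(=O)c3ccccc3)C=C[C@H](OC(=O)c3ccccc3)[C@@]2(CO)O1 | intermediate
12 | tribenzoate acetonide | CC1(C)O[C@H]2[C@H](OC(=O)c3ccccc3)C=C[C@H](OC(=O)c3ccccc3)[C@@]2(COC(=O)c3ccccc3)O1 | intermediate
13 | C1,C2-diol tribenzoate | O[C@H]1[C@H](OC(=O)c2ccccc2)C=C[C@H](OC(=O)c2ccccc2)[C@]1(O)COC(=O)c1ccccc1 | intermediate
14 | target | CC(=O)O[C@H]1[C@H](OC(=O)c2ccccc2)C=C[C@H](OC(=O)c2ccccc2)[C@]1(O)COC(=O)c1ccccc1 | target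

Total step count: 9. Longest linear sequence: 7 steps (steps 1, 2, 5–9 or steps 3, 4, 5–9).

Steps most likely to fail

1. Step 5.
- What may go wrong:
  - the doubly donor-substituted enal may react too slowly with a weakly nucleophilic diene;
  - the ketal may ionise under the acidic catalyst;
  - cycloaddition may occur at the formyl C=O instead of the C=C;
  - the formyl-endo preference or the facial selectivity may be eroded.
- Start and return: the fallback drops the cycloaddition for chiral-pool chemistry and ring-closing metathesis. It sets out from benzoyl chloride 3, the only route material it keeps, and comes back at 12.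
- Hydroxymethylation: commercial 2,3:5,6-di-O-isopropylidene-D-mannofuranose F1 undergoes the known aldol hydroxymethylation (aq HCHO, K2CO3, MeOH, reflux) to 2-C-(hydroxymethyl)-2,3:5,6-di-O-isopropylidene-D-mannofuranose F2. Its branched carbon, internal acetonide and C4 carbinol already correspond to C1, C2 and C3 of the target, with C7 in place.
- Vinyl addition: vinylmagnesium bromide opens the lactol to the vinyl carbinol triol F3. The new carbinol is C6, and its epimers are separated here.
- Benzoylation: 3 in pyridine gives the tribenzoate bis-acetonide F4.
- Selective hydrolysis: aqueous acetic acid removes only the terminal acetonide to give the terminal diol F5.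
- Olefination: I2/PPh3/imidazole in hot toluene (Garegg–Samuelsson olefination) converts the diol into the 1,7-diene F6.
- Ring closure: the second-generation Grubbs catalyst closes C4=C5 to give 12.

2. Step 2.
- What may go wrong: amine-induced aldol oligomerisation of the dialdehyde may outrun O-acylation, and the proportion of E,E isomer may stay low.
- Fallback: one dienolisation of a conjugated enal replaces two enolisations of a fragile dialdehyde. It sets out from 3 and comes back at 6.
- Sequence: (Z)-but-2-ene-1,4-diol F7 is monobenzoylated with 3 (Et3N, CH2Cl2, 0 °C) to (Z)-4-hydroxybut-2-en-1-yl benzoate F8. MnO2 oxidises this to 4-oxobut-2-en-1-yl benzoate F9, whose alkene geometry is immaterial because that bond becomes the central single bond of the diene. γ-Deprotonation and O-benzoylation (3, Et3N, DMAP), then the same iodine equilibration and crystallisation, give 6.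

3. Step 4.
- What may go wrong: ring-opening β-alkoxide expulsion from the palladium enolate may compete with β-hydride elimination, and the volatile product may be lost from DMSO.
- Fallback: a selenoxide syn-elimination replaces the palladium chemistry. It sets out from 8 and comes back at 9.
- Sequence: PhSeCl (CH2Cl2, −78 °C) converts 8 into 2,2-dimethyl-4-(phenylselanyl)-1,3-dioxolane-4-carbaldehyde F10. mCPBA at −78 °C gives the corresponding selenoxide F11. Warming in the presence of iPr2NH triggers syn-elimination towards the ring CH2 and gives 9.

Further compounds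
F1 | step 5 | 2,3:5,6-di-O-isopropylidene-D-mannofuranose (commercial, lactol) | OC1[C@H]2OC(C)(C)O[C@H]2[C@H](O1)[C@H]1COC(C)(C)O1
F2 | step 5 | 2-C-(hydroxymethyl)-2,3:5,6-di-O-isopropylidene-D-mannofuranose (lactol) | OC1[C@@]2(CO)OC(C)(C)O[C@H]2[C@H](O1)[C@H]1COC(C)(C)O1
F3 | step 5 | vinyl carbinol triol | C=C[C@H](O)[C@@]1(CO)OC(C)(C)O[C@H]1[C@H](O)[C@H]1COC(C)(C)O1
F4 | step 5 | tribenzoate bis-acetonide | C=C[C@H](OC(=O)c1ccccc1)[C@@]1(COC(=O)c2ccccc2)OC(C)(C)O[C@H]1[C@H](OC(=O)c1ccccc1)[C@H]1COC(C)(C)O1
F5 | step 5 | terminal diol | C=C[C@H](OC(=O)c1ccccc1)[C@@]1(COC(=O)c2ccccc2)OC(C)(C)O[C@H]1[C@H](OC(=O)c1ccccc1)[C@H](O)CO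
F6 | step 5 | 1,7-diene | C=C[C@H](OC(=O)c1ccccc1)[C@@]1(COC(=O)c2ccccc2)OC(C)(C)O[C@H]1[C@H](OC(=O)c1ccccc1)C=C
F7 | step 2 | (Z)-but-2-ene-1,4-diol (commercial) | OC/C=C\CO
F8 | step 2 | (Z)-4-hydroxybut-2-en-1-yl benzoate | O=C(OC/C=C\CO)c1ccccc1
F9 | step 2 | 4-oxobut-2-en-1-yl benzoate | O=CC=CCOC(=O)c1ccccc1
F10 | step 4 | 2,2-dimethyl-4-(phenylselanyl)-1,3-dioxolane-4-carbaldehyde (racemic) | CC1(C)OCC(C=O)([Se]c2ccccc2)O1
F11 | step 4 | 2,2-dimethyl-4-(phenylseleninyl)-1,3-dioxolane-4-carbaldehyde | CC1(C)OCC(C=O)([Se](=O)c2ccccc2)O1
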